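Everything rests on cutting the 1,2-dioxolane (O1–O2–C3–C4–C5) at C4–C5 and O2–C3. The feature used is the unsubstituted C4 methylene between the two methyl-bearing quaternary peroxide carbons C3 and C5, which is the footprint of a ketone-derived peroxycarbenium ion (C5) adding across a 1,1-disubstituted alkene (C4=C3). One counter-anion-controlled (3+2) annulation should close the ring, join both fragments and set C3 and C5. Its precursors are the triethylsilyl methoxy peroxyketal of the (4R)-methyl ketone that already carries the diene side chain and C7, and the triisopropylsilyl ether of 3-methylbut-3-en-1-ol, whose two-carbon arm is oxidised to the acid at the end.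

Key step: step 11

Assumption: ring atoms are numbered O1–O2–C3–C4–C5 with the acid arm on C3 and the chain running C6, C7 onward from C5; the sense of induction of the ligand named in step 4 is taken by analogy and is to be confirmed on a trial scale, the mirror-image ligand being used if it proves opposite; in step 11 a trial-scale run settles the choice of catalyst enantiomer.

Step 1
Reactants: 1 (E)-5-phenylpent-4-enoic acid
Product: 2 (E)-5-phenylpent-4-en-1-ol
Conditions: LiAlH4, THF, 0 °C to rt; then H2O, aq. NaOH
Reagents that add atoms: none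
Why: Hydride reduction of a carboxylic acid to the primary alcohol, in which the styrene double bond, not conjugated to the carbonyl group, should stay untouched.

Step 2
Reactants: 2 (E)-5-phenylpent-4-en-1-ol
Product: 3 1-phenyl-5-{[(4E)-5-phenylpent-4-en-1-yl]sulfanyl}-1H-tetrazole
Conditions: 1-phenyl-1H-tetrazole-5-thiol, PPh3, diisopropyl azodicarboxylate, THF, 0 °C to rt
Reagents that add atoms: 1-phenyl-1H-tetrazole-5-thiol, Sc1nnnn1-c1ccccc1
Why: Mitsunobu reaction, in which the phosphonium-activated primary alcohol is displaced by the acidic heteroaryl thiol in an SN2 step.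

Step 3
Reactants: 3 1-phenyl-5-{[(4E)-5-phenylpent-4-en-1-yl]sulfanyl}-1H-tetrazole
Product: 4 1-phenyl-5-{[(4E)-5-phenylpent-4-en-1-yl]sulfonyl}-1H-tetrazole
Conditions: (NH4)6Mo7O24·4H2O (cat.), 30% aq. H2O2, EtOH, 0 °C to rt
Reagents that add atoms: hydrogen peroxide, OO
Why: Molybdate-catalysed oxidation of a sulfide to the sulfone, in which the peroxomolybdate reacts at sulfur far faster than at the styrene double bond.

Step 4
Reactants: 5 6-bromohex-1-ene; 6 (E)-pent-3-en-2-one
Product: 8 (4R)-4-methyldec-9-en-2-one, via hex-5-en-1-ylmagnesium bromide 7 (not isolated)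
Conditions: 5, Mg, Et2O, rt; then added slowly to 6 (freshly distilled), CuBr·SMe2 (5 mol%), (S)-1-[(R_p)-2-(diphenylphosphino)ferrocenyl]ethyldicyclohexylphosphine (6 mol%), t-BuOMe, −75 °C; aq. NH4Cl
Reagents that add atoms: none
Why: Copper-catalysed enantioselective conjugate addition of a Grignard reagent to an acyclic (E)-enone, in which the chiral ferrocenyl diphosphine on copper selects the enone face and so sets C4 as R.

Step 5
Reactants: 8 (4R)-4-methyldec-9-en-2-one
Product: 9 (7R)-9,9-dimethoxy-7-methyldec-1-ene
Conditions: HC(OMe)3, MeOH, p-TsOH·H2O (cat.), rt; Et3N quench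
Reagents that add atoms: trimethyl orthoformate, COC(OC)OC; methanol, CO
Why: Acid-catalysed ketalisation driven by the orthoformate as water scavenger, with the stereocentre beta to the carbonyl group and therefore not open to epimerisation.

Step 6
Reactants: 9 (7R)-9,9-dimethoxy-7-methyldec-1-ene
Product: 10 (6R)-8,8-dimethoxy-6-methylnonanal
Conditions: O3, CH2Cl2, −78 °C; then PPh3, −78 °C to rt
Reagents that add atoms: ozone, [O-][O+]=O
Why: Ozonolysis of the only alkene present with reductive work-up should give the aldehyde, the ketal having no acetal hydrogen for ozone to attack and being stable to the neutral work-up.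

Step 7
Reactants: 4 1-phenyl-5-{[(4E)-5-phenylpent-4-en-1-yl]sulfonyl}-1H-tetrazole; 10 (6R)-8,8-dimethoxy-6-methylnonanal
Product: 11 [(1E,5E,11R)-13,13-dimethoxy-11-methyltetradeca-1,5-dien-1-yl]benzene
Conditions: 4, KN(SiMe3)2, 1,2-dimethoxyethane, −60 °C; then 10, −60 °C to rt; aq. NH4Cl
Reagents that add atoms: none
Why: Julia–Kocienski olefination, in which the potassium anion of the phenyltetrazolyl sulfone adds to the unbranched aldehyde and, after Smiles rearrangement and loss of SO2, should give the (E)-alkene, the base-stable ketal masking the ketone.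

Step 8
Reactants: 11 [(1E,5E,11R)-13,13-dimethoxy-11-methyltetradeca-1,5-dien-1-yl]benzene
Product: 12 (4R,9E,13E)-2-methoxy-4-methyl-14-phenyltetradeca-9,13-dien-2-yl hydroperoxide (both C2 epimers)
Conditions: H2O2 (anhydrous, ca. 2 M in Et2O, excess), 10-camphorsulfonic acid (cat.), Et2O, 0 °C; NaHCO3 quench
Reagents that add atoms: hydrogen peroxide, OO
Why: Acid-catalysed perhydrolysis of a ketal, in which one methoxy group is exchanged for hydroperoxide through the methoxycarbenium ion and the reaction is stopped at mono-exchange by low temperature and short time, both C2 epimers being usable because C2 is ionised in step 11.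

Step 9
Reactants: 12 (4R,9E,13E)-2-methoxy-4-methyl-14-phenyltetradeca-9,13-dien-2-yl hydroperoxide
Product: 13 triethyl{[(4R,9E,13E)-2-methoxy-4-methyl-14-phenyltetradeca-9,13-dien-2-yl]peroxy}silane (both C2 epimers)
Conditions: Et3SiCl, imidazole, DMF, 0 °C
Reagents that add atoms: chlorotriethylsilane, CC[Si](Cl)(CC)CC
Why: O-Silylation of the acidic hydroperoxide under basic conditions, chosen in place of a silyl triflate so that the acid-labile peroxyketal is not ionised.

Step 10
Reactants: 14 3-methylbut-3-en-1-ol
Product: 15 [(3-methylbut-3-en-1-yl)oxy]tri(propan-2-yl)silane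
Conditions: i-Pr3SiCl, imidazole, DMF, rt
Reagents that add atoms: chlorotri(propan-2-yl)silane, CC(C)[Si](Cl)(C(C)C)C(C)C
Why: Standard silylation of a primary alcohol, the bulky silyl group making the ether oxygen a poor ligand for silylium in step 11.

Step 11
Reactants: 13 triethyl{[(4R,9E,13E)-2-methoxy-4-methyl-14-phenyltetradeca-9,13-dien-2-yl]peroxy}silane; 15 [(3-methylbut-3-en-1-yl)oxy]tri(propan-2-yl)silane
Product: 16 {2-[(3R,5R)-3,5-dimethyl-5-[(2R,7E,11E)-2-methyl-12-phenyldodeca-7,11-dien-1-yl]-1,2-dioxolan-3-yl]ethoxy}tri(propan-2-yl)silane (silyloxyethyl arm on C3 trans to the C6 chain on C5)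
Conditions: N-triethylsilyl derivative of 3,3'-bis[3,5-bis(trifluoromethyl)phenyl]-1,1'-binaphthalene-2,2'-disulfonimide (10 mol%, of the enantiomeric series that gives the (3R,5R) product, preformed from the N–H imide and triethyl(2-methylallyl)silane), 15 (4 equiv), 2,6-di-tert-butyl-4-methylpyridine (10 mol%), toluene, −78 °C; Et3N quench
Reagents that add atoms: none
Why: Proposed new method: the N-silyl disulfonimide passes Et3Si+ to the methoxy oxygen of 13, Et3SiOMe departs, and the C5 peroxycarbenium ion remains in a contact ion pair with the chiral disulfonimide anion; the CH2 terminus of 15 then adds to C5 (C4–C5 bond) and the tertiary C3 cation is captured by the silylated peroxide oxygen O2 (O2–C3 bond), the Et3Si+ so released returning to the anion to carry the chain. The closest known reaction type is the (3+2) annulation of silyl peroxyketals with alkenes promoted by SnCl4 or Me3SiOTf, which is not stereocontrolled, taken together with silylium catalysis under chiral disulfonimide anions as known for Mukaiyama-type additions. The dioxolane ring is closed by a five-membered collapse of O2 onto the trigonal C3 carbenium centre, a cation–heteroatom combination in which no bond at C3 is broken, so that it is neither an exo nor an endo displacement. C5 (R) is to be set in the C–C bond formation by the anion, which must shield one face of the planar peroxycarbenium ion, and C3 (R in 16) in the ring closure, where the anion still paired with the cation and the preference of the bulky silyloxyethyl arm to lie trans to the C6 chain decide which face of C3 meets O2. The step needs face selectivity at both cationic centres and chemoselectivity for the alkene of 15; the latter rests on the higher nucleophilicity of a 1,1-disubstituted alkene (tertiary cation) over the two 1,2-disubstituted chain alkenes, on its use in excess, and on the chain length, which lets the chain alkenes reach C5 only through rings of eight or more members. The hindered pyridine removes stray protons that would isomerise 15, any exchange between the two silyl groups on the arm is harmless because both are removed in step 12, and C7 is not involved.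

Step 12
Reactants: 16 {2-[(3R,5R)-3,5-dimethyl-5-[(2R,7E,11E)-2-methyl-12-phenyldodeca-7,11-dien-1-yl]-1,2-dioxolan-3-yl]ethoxy}tri(propan-2-yl)silane
Product: 17 2-[(3R,5R)-3,5-dimethyl-5-[(2R,7E,11E)-2-methyl-12-phenyldodeca-7,11-dien-1-yl]-1,2-dioxolan-3-yl]ethan-1-ol
Conditions: Bu4NF, AcOH (1:1), THF, 0 °C to rt
Reagents that add atoms: none
Why: Fluoride-mediated cleavage of the silyl ether, which the peroxide should survive because both peroxide carbons are quaternary and offer no hydrogen for a base-induced Kornblum–DeLaMare fragmentation.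

Step 13
Reactants: 17 2-[(3R,5R)-3,5-dimethyl-5-[(2R,7E,11E)-2-methyl-12-phenyldodeca-7,11-dien-1-yl]-1,2-dioxolan-3-yl]ethan-1-ol
Product: 19 2-[(3S,5R)-3,5-dimethyl-5-[(2R,7E,11E)-2-methyl-12-phenyldodeca-7,11-dien-1-yl]-1,2-dioxolan-3-yl]acetic acid, via dioxolan-3-ylacetaldehyde 18 (not isolated)
Conditions: TEMPO (cat.), PhI(OAc)2 (2.5 equiv), MeCN/H2O (1:1), rt
Reagents that add atoms: water, O
Why: Oxoammonium-catalysed oxidation of the primary alcohol to the aldehyde, whose hydrate is oxidised on to the acid in the same flask under weakly acidic conditions that should spare the O–O bond and the disubstituted alkenes and avoid beta-elimination of the peroxide (the C3 descriptor changes from R to S only through the priority change of the arm).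

Compound list
1 | (E)-5-phenylpent-4-enoic acid | OC(=O)CC/C=C/c1ccccc1 | starting material
2 | (E)-5-phenylpent-4-en-1-ol | OCCC/C=C/c1ccccc1 | intermediate
3 | 1-phenyl-5-{[(4E)-5-phenylpent-4-en-1-yl]sulfanyl}-1H-tetrazole | C(CC/C=C/c1ccccc1)Sc1nnnn1-c1ccccc1 | intermediate
4 | 1-phenyl-5-{[(4E)-5-phenylpent-4-en-1-yl]sulfonyl}-1H-tetrazole | O=S(=O)(CCC/C=C/c1ccccc1)c1nnnn1-c1ccccc1 | intermediate
5 | 6-bromohex-1-ene | BrCCCCC=C | starting material
6 | (E)-pent-3-en-2-one | C/C=C/C(C)=O | starting material
7 | hex-5-en-1-ylmagnesium bromide | C=CCCCC[Mg]Br | intermediate (not isolated)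
8 | (4R)-4-methyldec-9-en-2-one | C[C@H](CCCCC=C)CC(C)=O | intermediate
9 | (7R)-9,9-dimethoxy-7-methyldec-1-ene | C[C@H](CCCCC=C)CC(C)(OC)OC | intermediate
10 | (6R)-8,8-dimethoxy-6-methylnonanal | C[C@H](CCCCC=O)CC(C)(OC)OC | intermediate
11 | [(1E,5E,11R)-13,13-dimethoxy-11-methyltetradeca-1,5-dien-1-yl]benzene (dimethyl ketal of (4R,9E,13E)-4-methyl-14-phenyltetradeca-9,13-dien-2-one) | C[C@H](CCCC/C=C/CC/C=C/c1ccccc1)CC(C)(OC)OC | intermediate
12 | (4R,9E,13E)-2-methoxy-4-methyl-14-phenyltetradeca-9,13-dien-2-yl hydroperoxide (both C2 epimers) | C[C@H](CCCC/C=C/CC/C=C/c1ccccc1)CC(C)(OC)OO | intermediate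
13 | triethyl{[(4R,9E,13E)-2-methoxy-4-methyl-14-phenyltetradeca-9,13-dien-2-yl]peroxy}silane (both C2 epimers) | C[C@H](CCCC/C=C/CC/C=C/c1ccccc1)CC(C)(OC)OO[Si](CC)(CC)CC | intermediate
14 | 3-methylbut-3-en-1-ol | C=C(C)CCO | starting material
15 | [(3-methylbut-3-en-1-yl)oxy]tri(propan-2-yl)silane | C=C(C)CCO[Si](C(C)C)(C(C)C)C(C)C | intermediate
16 | {2-[(3R,5R)-3,5-dimethyl-5-[(2R,7E,11E)-2-methyl-12-phenyldodeca-7,11-dien-1-yl]-1,2-dioxolan-3-yl]ethoxy}tri(propan-2-yl)silane | C[C@H](CCCC/C=C/CC/C=C/c1ccccc1)C[C@]1(C)C[C@@](C)(CCO[Si](C(C)C)(C(C)C)C(C)C)OO1 | intermediate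
17 | 2-[(3R,5R)-3,5-dimethyl-5-[(2R,7E,11E)-2-methyl-12-phenyldodeca-7,11-dien-1-yl]-1,2-dioxolan-3-yl]ethan-1-ol | C[C@H](CCCC/C=C/CC/C=C/c1ccccc1)C[C@]1(C)C[C@@](C)(CCO)OO1 | intermediate
18 | 2-[(3S,5R)-3,5-dimethyl-5-[(2R,7E,11E)-2-methyl-12-phenyldodeca-7,11-dien-1-yl]-1,2-dioxolan-3-yl]acetaldehyde | C[C@H](CCCC/C=C/CC/C=C/c1ccccc1)C[C@]1(C)C[C@@](C)(CC=O)OO1 | intermediate (not isolated)
19 | 2-[(3S,5R)-3,5-dimethyl-5-[(2R,7E,11E)-2-methyl-12-phenyldodeca-7,11-dien-1-yl]-1,2-dioxolan-3-yl]acetic acid | C[C@H](CCCC/C=C/CC/C=C/c1ccccc1)C[C@]1(C)C[C@@](C)(CC(=O)O)OO1 | target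

Total step count: 13 (Grignard formation counted within step 4).
Longest linear sequence: 9 steps (from 5 through steps 4, 5, 6, 7, 8, 9, 11, 12, 13; the branch from 1 through steps 1, 2, 3, 7, 8, 9, 11, 12, 13 is equally long).

Steps most likely to fail

1. Step 11. The anion may discriminate too weakly between the faces of the C5 peroxycarbenium ion, whose two substituents (methyl and a primary alkyl group) differ little, or between the faces of the C3 cation. Proton loss from the C3 cation may also compete with ring closure. The fallback uses known chemistry and moves the stereocontrol at C3 to the substrate. It sets out from 13 and returns at 19.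
 - Me3SiOTf-promoted Mukaiyama-type addition of 2-(trimethylsilyloxy)propene to the peroxycarbenium ion from 13 (CH2Cl2, −78 °C) should give (6R,11E,15E)-4,6-dimethyl-16-phenyl-4-[(triethylsilyl)peroxy]hexadeca-11,15-dien-2-one F1 as both C4 epimers.
 - 10-Camphorsulfonic acid in methanol should remove the peroxide silyl group and close the hydroperoxy ketone to the cyclic methyl peroxyketal 3-methoxy-3,5-dimethyl-5-[(2R,7E,11E)-2-methyl-12-phenyldodeca-7,11-dien-1-yl]-1,2-dioxolane F2.
 - Me3SiOTf then ionises F2 at C3, and 1-(ethylsulfanyl)-1-(trimethylsilyloxy)ethene should add to the cyclic peroxycarbenium ion on the face away from the larger C5 substituent. This places the new arm trans to the C6 chain and gives S-ethyl 2-[(3S,5R)-3,5-dimethyl-5-[(2R,7E,11E)-2-methyl-12-phenyldodeca-7,11-dien-1-yl]-1,2-dioxolan-3-yl]ethanethioate F3.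
 - C5 is formed without control in the first operation, so the C5 epimers (diastereomers through C7) would have to be separated by preparative chromatography at the stage of F3.
 - LiOH in aqueous THF at 0 °C then hydrolyses F3 to 19.

2. Step 8. The exchange may run on to the geminal bis-hydroperoxide, or moisture may hydrolyse the ketal back to the ketone, so that mono-exchange cannot be held. The fallback replaces substitution by addition; it sets out from 11 and returns at 12.
 - Me3SiOTf and i-Pr2NEt (CH2Cl2, −20 °C to rt) eliminate methanol from the ketal under kinetic conditions to give the less substituted methyl enol ether [(1E,5E,11R)-13-methoxy-11-methyltetradeca-1,5,13-trien-1-yl]benzene F4.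
 - Acid-catalysed Markovnikov addition of ethereal H2O2 (pyridinium p-toluenesulfonate, Et2O, 0 °C) across the enol ether then gives 12, with one equivalent of H2O2 consumed per double bond and no second methoxy group left to exchange.

3. Step 4. Enantiofacial selectivity may be poor with the small beta-methyl enone, 1,2-addition may compete, and radical cyclisation during formation of the Grignard reagent may contaminate it. The last would be purged in step 6, since the cyclised by-product has no alkene. The fallback replaces catalyst control by a covalently bound auxiliary; it sets out from 5 (through 7) and returns at 8.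
 - (4R)-4-Phenyl-1,3-oxazolidin-2-one is acylated (n-BuLi, (E)-but-2-enoyl chloride, THF, −78 °C) to (4R)-3-[(2E)-but-2-enoyl]-4-phenyl-1,3-oxazolidin-2-one F5.
 - The Grignard reagent 7 with CuBr·SMe2 (THF/Me2S, −78 to −20 °C) should add to the magnesium-chelated s-cis imide on the face away from the phenyl group, giving (4R)-3-[(3R)-3-methylnon-8-enoyl]-4-phenyl-1,3-oxazolidin-2-one F6, which can be purified as a single diastereomer.
 - Me(MeO)NH·HCl and AlMe3 (CH2Cl2, 0 °C) release the auxiliary and give (3R)-N-methoxy-N,3-dimethylnon-8-enamide F7.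
 - MeMgBr (THF, 0 °C) converts F7 into ketone 8.

Further compounds
F1 | step 11 | (6R,11E,15E)-4,6-dimethyl-16-phenyl-4-[(triethylsilyl)peroxy]hexadeca-11,15-dien-2-one (both C4 epimers) | C[C@H](CCCC/C=C/CC/C=C/c1ccccc1)CC(C)(CC(C)=O)OO[Si](CC)(CC)CC
F2 | step 11 | 3-methoxy-3,5-dimethyl-5-[(2R,7E,11E)-2-methyl-12-phenyldodeca-7,11-dien-1-yl]-1,2-dioxolane (epimers at C3 and C5) | C[C@H](CCCC/C=C/CC/C=C/c1ccccc1)CC1(C)CC(C)(OC)OO1
F3 | step 11 | S-ethyl 2-[(3S,5R)-3,5-dimethyl-5-[(2R,7E,11E)-2-methyl-12-phenyldodeca-7,11-dien-1-yl]-1,2-dioxolan-3-yl]ethanethioate | C[C@H](CCCC/C=C/CC/C=C/c1ccccc1)C[C@]1(C)C[C@@](C)(CC(=O)SCC)OO1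
F4 | step 8 | [(1E,5E,11R)-13-methoxy-11-methyltetradeca-1,5,13-trien-1-yl]benzene | C[C@H](CCCC/C=C/CC/C=C/c1ccccc1)CC(=C)OC
F5 | step 4 | (4R)-3-[(2E)-but-2-enoyl]-4-phenyl-1,3-oxazolidin-2-one | O=C1OC[C@@H](c2ccccc2)N1C(=O)/C=C/C
F6 | step 4 | (4R)-3-[(3R)-3-methylnon-8-enoyl]-4-phenyl-1,3-oxazolidin-2-one | O=C1OC[C@@H](c2ccccc2)N1C(=O)C[C@H](C)CCCCC=C
F7 | step 4 | (3R)-N-methoxy-N,3-dimethylnon-8-enamide | CON(C)C(=O)C[C@H](C)CCCCC=C
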